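**Retrosynthetic overview**

1. Final bond: side-chain C1'–C2' by a visible-light decarboxylative radical hydroalkylation of an (8R)-5-methylidene-tetrahydroquinolin-4-one with 5-phenylpentanoic acid; C5–H is delivered anti to the C8-OMe, giving the 5,8-cis product.
2. Carbocycle (C4a–C5) by 6-exo Heck cyclisation of a 5-iodo-4-pyridone carrying an (R)-1-methoxypent-4-enyl arm at C6.
3. N-Methoxy-4-pyridone ring from a 1,3,5-triketone and MeONH2; the triketone from a Claisen condensation of an (R)-α-methoxy ester with the dianion of 3-methoxypentane-2,4-dione.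
4. The C8 stereocentre is bought as methyl (R)-glycidate (L-serine-derived), opened with allylMgCl and O-methylated.
5. Ring order: pyridone first, carbocycle second, side chain last.

Assumption: positions are numbered as in 5,6,7,8-tetrahydroquinolin-4(1H)-one; the target SMILES corresponds to (5S,8R), i.e. 5,8-cis. Methyl (R)-glycidate is taken as a catalogue chiral building block.

**Route**

Step 1
Reactants: 1, methyl (2R)-oxirane-2-carboxylate (methyl (R)-glycidate); 2, allylmagnesium chloride
Product: 3, methyl (2R)-2-hydroxyhex-5-enoate
Conditions: 2 (1.3 equiv), CuI (10 mol%), THF, −78 → −40 °C; aq NH4Cl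
Reagents that add atoms: none besides reactant 2 (allyl group, C=CC[Mg]Cl)
Why: Cu-catalysed SN2 epoxide opening at the unsubstituted C3 of the glycidic ester, which outpaces ester addition at −78 °C; the C2 stereocentre (future C8) is not touched.

Step 2
Reactants: 3, methyl (2R)-2-hydroxyhex-5-enoate
Product: 4, methyl (2R)-2-methoxyhex-5-enoate
Conditions: MeI, Ag2O, MeCN, rt, dark
Reagents that add atoms: iodomethane, CI
Why: Purdie O-methylation under non-basic conditions, so the α-stereocentre does not epimerise and the alkene is untouched.

Step 3 (side branch)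
Reactants: 5, methoxyacetone
Product: 6, 3-methoxypentane-2,4-dione
Conditions: Ac2O, BF3·OEt2, 0 °C → rt; then aq NaOAc, 80 °C
Reagents that add atoms: acetic anhydride, CC(=O)OC(C)=O
Why: BF3-mediated C-acetylation of a methyl methylene ketone (Meerwein/Hauser β-diketone synthesis) at the methylene carbon via the more substituted, alkoxy-stabilised enol.

Step 4
Reactants: 4, methyl (2R)-2-methoxyhex-5-enoate; 6, 3-methoxypentane-2,4-dione
Product: 7, (7R)-3,7-dimethoxyundec-10-ene-2,4,6-trione (keto/enol tautomers; C3 is labile and undefined)
Conditions: 6 (2.2 equiv), LDA (4.4 equiv), THF, −78 → 0 °C; then 4, −78 → 0 °C; AcOH quench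
Reagents that add atoms: none besides reactant 6
Why: Claisen-type acylation of the β-diketone 1,3-dianion (Hauser dianion) at its terminal carbon; the α-methoxy ester is far less acidic than the enolate partners, so the stereocentre is not enolised.

Step 5
Reactants: 7, (7R)-3,7-dimethoxyundec-10-ene-2,4,6-trione
Product: 8, 1,3-dimethoxy-6-[(1R)-1-methoxypent-4-en-1-yl]-2-methylpyridin-4(1H)-one
Conditions: MeONH2·HCl, NaOAc, AcOH/EtOH, 80 °C
Reagents that add atoms: O-methylhydroxylamine hydrochloride, CON.Cl
Why: 4-Pyridone synthesis by condensation of a 1,3,5-triketone (via its γ-pyrone/enaminone) with a primary amine; N bridges the two terminal carbonyls with loss of 2 H2O, and C8–H is not enolised because the adjacent carbonyl is tied up in the vinylogous system.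

Step 6
Reactants: 8
Product: 9, 5-iodo-1,3-dimethoxy-6-[(1R)-1-methoxypent-4-en-1-yl]-2-methylpyridin-4(1H)-one
Conditions: NIS (1.1 equiv), MeCN, 0 °C → rt, dark
Reagents that add atoms: N-iodosuccinimide, O=C1CCC(=O)N1I
Why: Electrophilic iodination at the only ring C–H, the nucleophilic α-carbon of the vinylogous amide; the unactivated terminal alkene does not react without a strong nucleophile.

Step 7
Reactants: 9
Product: 10, (8R)-1,3,8-trimethoxy-2-methyl-5-methylidene-5,6,7,8-tetrahydroquinolin-4(1H)-one
Conditions: Pd(OAc)2 (5 mol%), PPh3 (12 mol%), Ag2CO3 (2 equiv), MeCN, 80 °C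
Reagents that add atoms: none
Why: Intramolecular Mizoroki–Heck reaction, 6-exo-trig; β-hydride elimination can only use C5–H, giving the exocyclic methylene, and Ag2CO3 suppresses Pd–H re-addition and isomerisation to the endocyclic alkene.

Step 8
Reactants: 10; 11, 5-phenylpentanoic acid
Product: 12, Waltherione H, (5S,8R)-1,3,8-trimethoxy-2-methyl-5-(5-phenylpentyl)-5,6,7,8-tetrahydroquinolin-4(1H)-one
Conditions: 11 (3 equiv), N-hydroxyphthalimide, DIC, DMAP (cat.), CH2Cl2, rt (redox-active ester formed in situ); then 10, Hantzsch ester (3 equiv), Ru(bpy)3(PF6)2 (1 mol%), i-Pr2NEt, 450 nm LEDs, 10 °C, Ar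
Reagents that add atoms: none besides reactant 11 (4-phenylbutyl fragment after loss of CO2); C5–H comes from the Hantzsch ester
Why: Proposed new method: visible-light decarboxylative radical hydroalkylation of a 5-methylidene-tetrahydroquinolin-4-one (a cross-conjugated 2-amino-1,3-diene, not a Michael acceptor), in which the 4-phenylbutyl radical (SET reduction of the NHPI ester, −CO2) adds to the exocyclic CH2 to give a planar, pyridone-conjugated C5 radical that is quenched by H-atom transfer from the bulky Hantzsch ester along the axial trajectory anti to the C8-OMe (held pseudoaxial by A1,3 strain with N-OMe), so C5–H ends up trans to OMe and the chain cis, giving (5S) under control of the purchased C8 centre; the closest known reaction is the photoredox Giese-type hydroalkylation of styrenes and Michael acceptors with redox-active esters and Hantzsch ester.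

**Compound list**

1 | methyl (2R)-oxirane-2-carboxylate | COC(=O)[C@H]1CO1 | starting material
2 | allylmagnesium chloride | C=CC[Mg]Cl | starting material
3 | methyl (2R)-2-hydroxyhex-5-enoate | COC(=O)[C@H](O)CCC=C | intermediate
4 | methyl (2R)-2-methoxyhex-5-enoate | COC(=O)[C@H](OC)CCC=C | intermediate
5 | methoxyacetone | COCC(C)=O | starting material
6 | 3-methoxypentane-2,4-dione | CC(=O)C(OC)C(C)=O | intermediate
7 | (7R)-3,7-dimethoxyundec-10-ene-2,4,6-trione | CC(=O)C(OC)C(=O)CC(=O)[C@H](OC)CCC=C | intermediate
8 | 1,3-dimethoxy-6-[(1R)-1-methoxypent-4-en-1-yl]-2-methylpyridin-4(1H)-one | COc1c(C)n(OC)c([C@H](OC)CCC=C)cc1=O | intermediate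
9 | 5-iodo-1,3-dimethoxy-6-[(1R)-1-methoxypent-4-en-1-yl]-2-methylpyridin-4(1H)-one | COc1c(C)n(OC)c([C@H](OC)CCC=C)c(I)c1=O | intermediate
10 | (8R)-1,3,8-trimethoxy-2-methyl-5-methylidene-5,6,7,8-tetrahydroquinolin-4(1H)-one | COc1c(C)n(OC)c2c(c1=O)C(=C)CC[C@H]2OC | intermediate
11 | 5-phenylpentanoic acid | OC(=O)CCCCc1ccccc1 | starting material
12 | Waltherione H, (5S,8R)-1,3,8-trimethoxy-2-methyl-5-(5-phenylpentyl)-5,6,7,8-tetrahydroquinolin-4(1H)-one | COc1c(C)n(OC)c2c(c1=O)[C@@H](CCCCCc1ccccc1)CC[C@H]2OC | target

**Step count**

Total steps: 8. Longest linear sequence: 7 (1 → 3 → 4 → 7 → 8 → 9 → 10 → 12; step 3 is a one-step side branch).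

**Three steps most likely to fail, with fallbacks**

1. Step 8 (proposed new step). Risks: modest cis/trans ratio in the H-atom transfer, premature reduction of the alkyl radical, or exo-to-endo alkene isomerisation of 10. Fallback (known chemistry): hydroborate 10 with 9-BBN (boron to the CH2, H to C5 from the face anti to C8-OMe), then Pd/PCy3 alkyl–alkyl Suzuki–Miyaura coupling of the primary alkylborane with (4-bromobutyl)benzene.

2. Step 7 (Heck cyclisation). Risks: isomerisation of the exocyclic methylene to the endocyclic 5-methyl alkene, or loss of MeOH from C8 leading to aromatisation. Fallback: cleave the terminal alkene of 9 to the aldehyde (OsO4/NaIO4), close the ring by intramolecular Nozaki–Hiyama–Kishi reaction (CrCl2/cat. NiCl2), oxidise the C5 carbinol to the ketone (DMP) and methylenate (Ph3P=CH2) to reach 10.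

3. Step 5 (direct N-methoxypyridone formation). Risks: methoxyamine stalls at oxime ethers or condenses at the central carbonyl. Fallback: cyclodehydrate 7 to the γ-pyrone with TFA, convert it with NH2OH to the N-hydroxy-4-pyridone, then O-methylate the N–OH with MeI/K2CO3.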